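**Retrosynthetic overview**
- The lactol (C-9′) is made last, by DIBAL reduction of a trans-fused lactone, which also frees the phenols; the epimerisable aldehyde oxidation level never exists earlier.
- Ring B (tetrahydrofuran) is closed by SN2 cyclodehydration at C-9 (O-7′ → C-9, retention at C-7′) on a diol obtained by borane reduction of a C-9 acid.
- The C-8′–C-7′ bond comes from an anti-aldol of a lactone-acid dianion with the aryl aldehyde, anti to the substituents already on ring A; this fixes the trans ring-fusion relationship.
- The lactone acid comes from a D-proline mono-aldol that desymmetrises succinaldehyde (sets C-7/C-8; lactol capture differentiates C-9 from C-9′), then oxidation.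
- Ring order: ring A first (lactol, then lactone), ring B second. Starting materials: vanillin and 2,5-dimethoxytetrahydrofuran.

Assumption: the SMILES is taken exactly as written; it encodes (7S,8S,7′R,8′S,9′R), a trans-fused 3,7-dioxabicyclo[3.3.0]octane with each aryl cis to the neighbouring ring-fusion substituent, and the route targets that isomer under kinetic control throughout.

Numbering used below (lignan): C-7/C-7′ = ArCH–O; C-8/C-8′ = ring-fusion CH; C-9 = OCH2; C-9′ = lactol carbon. Ring A = O–C7–C8–C8′–C9′; ring B = O–C7′–C8′–C8–C9. Ar = 3-methoxy-4-(pivaloyloxy)phenyl.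

**Step 1**
Reactants: 1, vanillin
Product: 2, 4-formyl-2-methoxyphenyl pivalate
Conditions: PivCl (1.15 equiv), Et3N, DMAP (5 mol%), CH2Cl2, 0 °C → rt
Reagents that add atoms: pivaloyl chloride, CC(C)(C)C(=O)Cl
Why: Phenol O-acylation; the hindered, non-enolisable pivalate resists acyl transfer to proline and to enolates, makes the aldehyde a better aldol acceptor, damps benzylic C–O ionisation, and is cleaved by DIBAL in the last step.

**Step 2**
Reactants: 3, 2,5-dimethoxytetrahydrofuran (cis/trans mixture)
Product: 4, succinaldehyde
Conditions: H2O, 90 °C, 2 h; distil off MeOH; CH2Cl2 extraction, short-path distillation; use the same day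
Reagents that add atoms: water, O
Why: Acetal hydrolysis of the cyclic bis-acetal unmasks the symmetric 1,4-dialdehyde (no stereocentres), used fresh to avoid oligomerisation.

**Step 3 (key step)**
Reactants: 4, succinaldehyde (2 equiv); 2, vanillin pivalate (1 equiv)
Product: 5, (2S,3R)-5-hydroxy-2-Ar-oxolane-3-carbaldehyde (2,3-cis; lactol anomers at C-5); in lignan numbering C-7 S, C-8 set, C-9 = free CHO, C-9′ = lactol
Conditions: D-proline (20 mol%), DMF, 4 °C, 4 added by syringe pump over 20 h; cold pH 7 buffer/EtOAc work-up; crude used at once
Reagents that add atoms: none (all heavy atoms come from 2 and 4)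
Why: Proposed new method: a proline enamine cross-aldol with succinaldehyde as donor. The closest known reactions are the List–Houk/MacMillan proline cross-aldol of aldehyde donors with aryl aldehydes, the proline aldol of methyl 4-oxobutanoate with aryl aldehydes, and the proline self-aldol of succinaldehyde. The E-enamine of one CHO attacks the Si face of ArCHO through the acid-bound chair transition state to give the anti aldol (C-7 S, aryl and CHO cis on the ring). The new 7-OH at once closes a five-membered lactol on the remote CHO, which makes the two ends of the dialdehyde different and suppresses a second aldol.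

**Step 4**
Reactants: 5
Product: 6, (2S,3R)-2-Ar-5-oxooxolane-3-carboxylic acid (cis)
Conditions: TEMPO (0.2 equiv), PhI(OAc)2 (3 equiv), MeCN–H2O 1:1, 0 °C → rt; NaHCO3 extraction, acidify to pH 3, crystallise
Reagents that add atoms: water, O (the new carboxyl oxygen)
Why: Oxoammonium (TEMPO) oxidation takes the lactol to the γ-lactone and the aldehyde, via its hydrate, to the acid; this locks the O-7–C-9′ ring, removes the epimerisable β-oxy aldehyde without touching a stereocentre, and allows purification (and dr/ee upgrade) by acid–base extraction and crystallisation.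

**Step 5**
Reactants: 6 (1 equiv); 2 (1.3 equiv)
Product: 7, (2S,3R,4S)-4-[(R)-hydroxy(Ar)methyl]-2-Ar-5-oxooxolane-3-carboxylic acid
Conditions: LiHMDS (2.3 equiv), THF, −78 °C, 45 min; 2 in THF, −78 °C, 30 min; AcOH quench at −78 °C
Reagents that add atoms: none (atoms come from 2 and 6)
Why: Aldol addition of a carboxylate/lactone-enolate dianion (paraconic-acid dianion chemistry): deprotonation occurs at the lactone α-CH2 (C-8′), the aldehyde adds to the face opposite the cis C-8 carboxylate and C-7 aryl (C-8′ trans to C-8), and the ring-locked E-enolate reacts through a Zimmerman–Traxler chair to give the anti carbinol (C-7′ R); the minor syn epimer is removed by crystallisation or chromatography.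

**Step 6**
Reactants: 7
Product: 8, (3S,4S,5S)-3-[(R)-hydroxy(Ar)methyl]-4-(hydroxymethyl)-5-Ar-oxolan-2-one
Conditions: BH3·SMe2 (3 equiv), THF, 0 °C → rt; MeOH quench; neutral work-up, used directly
Reagents that add atoms: none (hydride only)
Why: Chemoselective borane reduction of the carboxylic acid (via the acyloxyborane) in the presence of the lactone and the hindered aryl esters; no stereocentre is touched, and C-9 (CH2OH) and C-9′ (lactone) are now fixed at different oxidation levels.

**Step 7**
Reactants: 8
Product: 9, (3S,3aS,6R,6aS)-3,6-bis-Ar-tetrahydro-1H,3H-furo[3,4-c]furan-1-one (trans-fused lactone/tetrahydrofuran)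
Conditions: PPh3 (1.6 equiv), DIAD (1.5 equiv), THF (0.02 M), 0 °C → rt
Reagents that add atoms: none (loss of water)
Why: Mitsunobu cyclodehydration (intramolecular Williamson-type SN2): the unhindered primary C-9 alcohol is activated as its oxyphosphonium and displaced 5-exo-tet by the 7′-OH, so the bond forms at the CH2 and C-7′ keeps its configuration; because C-9 and C-7′ sit on trans substituents of the lactone, only the trans-fused bicycle can form, irreversibly and under neutral conditions that do not enolise C-8′.

**Step 8**
Reactants: 9
Product: 10, the target, (7S,8S,7′R,8′S,9′R)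
Conditions: DIBAL-H (5.5 equiv), CH2Cl2–toluene, −78 °C, 1 h; MeOH at −78 °C, then aq. Rochelle salt/pH 7 buffer, 0 °C; neutral silica or crystallisation
Reagents that add atoms: none (hydride only; the pivaloyl groups leave)
Why: DIBAL half-reduction of the γ-lactone to the lactol through the tetrahedral aluminate at −78 °C, with reductive cleavage of both aryl pivalates to aluminium phenoxides in the same pot; no acid or base meets the product, so C-8′ is not epimerised to the cis-fused series, and the lactol rests as the 9′R anomer (OH trans to the C-8′ substituent), the anomers interconverting by ring–chain tautomerism.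

**Compound list**
1 | vanillin | COc1cc(C=O)ccc1O | starting material
2 | 4-formyl-2-methoxyphenyl pivalate | COc1cc(C=O)ccc1OC(=O)C(C)(C)C | intermediate
3 | 2,5-dimethoxytetrahydrofuran (cis/trans) | COC1CCC(OC)O1 | starting material
4 | succinaldehyde | O=CCCC=O | intermediate
5 | (2S,3R)-5-hydroxy-2-Ar-oxolane-3-carbaldehyde (cis, anomers) | COc1cc([C@H]2OC(O)C[C@H]2C=O)ccc1OC(=O)C(C)(C)C | intermediate
6 | (2S,3R)-2-Ar-5-oxooxolane-3-carboxylic acid (cis) | COc1cc([C@H]2OC(=O)C[C@H]2C(=O)O)ccc1OC(=O)C(C)(C)C | intermediate
7 | (2S,3R,4S)-4-[(R)-hydroxy(Ar)methyl]-2-Ar-5-oxooxolane-3-carboxylic acid | COc1cc([C@H]2OC(=O)[C@H]([C@@H](O)c3ccc(OC(=O)C(C)(C)C)c(OC)c3)[C@H]2C(=O)O)ccc1OC(=O)C(C)(C)C | intermediate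
8 | (3S,4S,5S)-3-[(R)-hydroxy(Ar)methyl]-4-(hydroxymethyl)-5-Ar-oxolan-2-one | COc1cc([C@H]2OC(=O)[C@H]([C@@H](O)c3ccc(OC(=O)C(C)(C)C)c(OC)c3)[C@H]2CO)ccc1OC(=O)C(C)(C)C | intermediate
9 | (3S,3aS,6R,6aS)-3,6-bis-Ar-tetrahydro-1H,3H-furo[3,4-c]furan-1-one (trans-fused) | COc1cc([C@H]2OC(=O)[C@H]3[C@H]2CO[C@H]3c2ccc(OC(=O)C(C)(C)C)c(OC)c2)ccc1OC(=O)C(C)(C)C | intermediate
10 | target as specified, (7S,8S,7′R,8′S,9′R) | COc1cc([C@H]2O[C@@H](O)[C@H]3[C@H]2CO[C@H]3c2ccc(O)c(OC)c2)ccc1O | target

**Step count**
Total: 8 steps. Longest linear sequence: 7 steps (3 → 4 → 5 → 6 → 7 → 8 → 9 → 10; the same length from 1 via 2).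

**Steps most likely to fail, with fallbacks**
1. Step 7: the closure pays the trans-fusion strain, and Mitsunobu dehydration of the β-hydroxy lactone to the α-arylidene lactone may compete. Fallback: form the O-7′–C-9 bond by reductive etherification instead of SN2. Oxidise only the primary alcohol of 8 to the C-9 aldehyde (TEMPO, 1.1 equiv PhI(OAc)2, CH2Cl2), then reduce the derived cyclic oxocarbenium with Et3SiH/BF3·OEt2 at −78 °C; the lactone is inert and C-7′ is retained.
2. Step 3: succinaldehyde may self-condense faster than it adds to 2, or the anti/syn ratio may be modest. Fallback: auxiliary-controlled anti-aldol. Use the Mg-catalysed (MgCl2, Et3N, TMSCl) anti-aldol of the N-(3-methoxycarbonylpropanoyl)oxazolidinone (auxiliary enantiomer chosen for 7S) with 2, then acid-mediated desilylation/lactonisation and LiOH/H2O2 cleavage to reach 6.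
3. Step 8: the strained lactol aluminate may open and be over-reduced by the excess hydride needed for the pivalates, or C-8′ may epimerise on work-up. Fallback: trap the lactol as it forms. Use 1.1 equiv DIBAL (lactone only) with in situ O-silylation of the aluminate (TBSOTf/2,6-lutidine), remove the pivalates on this base-stable acetal (K2CO3, MeOH), then release the lactol with buffered fluoride (TBAF/AcOH).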